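**Plan**

1. Numbering (spiro[4.5]decane): C1 CH(OH), C2 CH bearing the triene, C3/C4 CH2, C5 spiro carbon, C6 C(CH3)OH, C7/C8 CH2, C9 alkylidene carbon, C10 CH bearing (CH2)3OH.
2. Cuts, in retrosynthetic order: the triene between its 2-alkenyl carbon and the dienyl unit (Stille); the C9 enal (back to a C9 ketone); the C2-acetyl/C1–O pair (an isoxazoline on a C1=C2 alkene); C6–CH3; then C2–C3 and C1–C5 together, a formal [3+2] of a spirocyclopropyl cyclohexanone with a two-carbon alkyne unit.
3. Enabling feature: C5 is the α-carbon of the C6 carbinol (a ketone one step earlier), so C3–C4–C5 can be stored as a cyclopropane that a ketyl at C6 opens to a C3 radical/C5 enolate pair. The C9 oxygen, 1,3 to C5 and cis to the C10 chain, carries the C1≡C2 unit on a temporary O–SiMe2 tether.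
4. Forward order: cyclohexenone → conjugate addition and spirocyclopropanation → key step closes the cyclopentene (plus a temporary oxasilinane) → C6 methyl carbinol → tether removed → isoxazoline → C9 enal → side chain.
5. Stereochemistry: C10 from ligand-controlled asymmetric conjugate addition; C5 from the tether; C6 from attack on the convex face of the bridged tricycle; C1/C2 from alkoxide-directed cis cycloaddition; alkene geometries from anti-carbomagnesiation/iodinolysis, the (E)-bis-stannane and the more stable (Z)-enal.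

Key step: step 6

Assumption: compounds 1, 2, 10, 11, 29, 30, 34 and N-hydroxyacetimidoyl chloride are taken as purchasable; the ligand enantiomer in step 1 is the one that delivers the (6S) adduct.

**Step 1**
Reactants: 1 1,4-dioxaspiro[4.5]dec-6-en-8-one; 2 1-[(3-bromopropoxy)methyl]-4-methoxybenzene
Product: 5 (6S,7R)-7-[(dimethylamino)methyl]-6-{3-[(4-methoxyphenyl)methoxy]propyl}-1,4-dioxaspiro[4.5]decan-8-one, via Grignard reagent 3 (not isolated), via magnesium enolate 4 (not isolated)
Conditions: Mg, THF (2 → 3); CuBr·SMe2 (5 mol %), the appropriate enantiomer of 1-[2-(diphenylphosphino)ferrocenyl]ethyldicyclohexylphosphine (Josiphos, 6 mol %), t-BuOMe, −75 °C; then CH2=NMe2+ I−, THF, −75 → 0 °C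
Reagents that add atoms: N,N-dimethylmethyleneiminium iodide (Eschenmoser's salt), C=[N+](C)C.[I-]
Why: Copper-catalysed asymmetric conjugate addition of the Grignard reagent should set the side-chain stereocentre under ligand control, and the regiodefined magnesium enolate is trapped in a Mannich reaction anti to the new substituent.

**Step 2**
Reactants: 5
Product: 8 7-spirocyclopropane of (6S)-6-{3-[(4-methoxyphenyl)methoxy]propyl}-1,4-dioxaspiro[4.5]decan-8-one, via methiodide 6 (not isolated), via methylidene ketone 7 (not isolated)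
Conditions: MeI, THF, rt; evaporate; Me3S(O)I, NaH, DMSO, rt
Reagents that add atoms: trimethylsulfoxonium iodide, C[S+](C)(C)=O.[I-]
Why: The sulfoxonium ylide should first eliminate trimethylamine from the methiodide (E1cB) and then cyclopropanate the exocyclic enone in a Corey–Chaykovsky reaction, without touching the side-chain stereocentre.

**Step 3**
Reactants: 8
Product: 9 (8S)-8-{3-[(4-methoxyphenyl)methoxy]propyl}spiro[2.5]octane-4,7-dione
Conditions: PPTS, acetone/H2O, 50 °C
Reagents that add atoms: water, O
Why: Mild acid-catalysed ketal hydrolysis should free the C7 ketone while leaving the cyclopropyl ketone, the 4-methoxybenzyl ether and the α-stereocentre intact.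

**Step 4**
Reactants: 10 dichlorodimethylsilane; 11 ethynylmagnesium bromide
Product: 12 chloro(ethynyl)dimethylsilane
Conditions: 10 (4 equiv), THF, −78 °C → rt; distillation
Reagents that add atoms: none
Why: Nucleophilic substitution at silicon by the alkynyl Grignard reagent, kept to mono-substitution by the excess of dichlorosilane.

**Step 5**
Reactants: 9; 12
Product: 14 (7R,8S)-7-{[ethynyl(dimethyl)silyl]oxy}-8-{3-[(4-methoxyphenyl)methoxy]propyl}spiro[2.5]octan-4-one, via lithium alkoxide 13 (not isolated)
Conditions: LiBH(s-Bu)3 (1.05 equiv), THF, −78 °C; then 12 (1.5 equiv), −78 → 0 °C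
Reagents that add atoms: none
Why: The bulky hydride should reduce the C7 ketone (the cyclopropyl ketone is more hindered and less electrophilic) from the equatorial direction to the axial alcohol cis to the side chain, and the alkoxide is O-silylated in the same flask.

**Step 6**
Reactants: 14
Product: 15 bridged tricyclic siloxane: 10-{3-[(4-methoxyphenyl)methoxy]propyl}spiro[4.5]dec-1-en-6-one in which C1 and the C9 oxygen are joined by SiMe2 (C5–C1 bond, C9–O and C10 chain cis on the cyclohexanone)
Conditions: SmI2 (20 mol %), Sm metal (20 mol %), THF (0.01 M), 55 °C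
Reagents that add atoms: none
Why: Proposed new method: electron transfer from SmI2 to the cyclopropyl ketone gives a ketyl whose β-scission (either of the two equivalent spiro C–CH2 bonds) leaves a primary radical and a trivalent samarium enolate; the radical adds to the terminal alkyne carbon, the α-silyl vinyl radical so formed attacks the enolate carbon, and the new ketyl returns its electron to samarium, so that C2–C3 and then C1–C5 of the spiro[4.5]decene (product numbering) form in one catalytic radical relay. The closest known reaction type is the SmI2-catalysed intermolecular formal [3+2] coupling of alkyl cyclopropyl ketones with alkynes; holding the alkyne on an O–SiMe2 tether is the new element. The cyclopentene is closed by a 5-exo-trig attack of the vinyl radical on the enolate double bond, which at the same stroke closes the six-membered oxasilinane (a bicyclo[3.3.1] array with the cyclohexanone); the preceding radical addition to the alkyne is endo with respect to the tether but preorganised, because the axial O–Si–C≡C arm lies under the CH2CH2 radical chain. The only new stereocentre, the spiro carbon, is set by the tether: anchored on the axial C9 oxygen cis to the C10 side chain, the vinyl radical can reach the enolate only on that face, which is also the chair-like axial trajectory, and this overrides the preference of an untethered partner to enter anti to the side chain. The step needs radical addition to the alkyne to outrun reduction or hydrogen abstraction of the primary radical, which high dilution, a low SmI2 loading with samarium metal as reservoir and the proximity of the tethered alkyne should secure; addition with the opposite regiochemistry would give an isomeric vinylsilane that converges on the same cyclopentene in step 8.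

**Step 7**
Reactants: 15
Product: 16 6-hydroxy-6-methyl analogue of 15 (CH3 trans and OH cis to the C5–C1 bond)
Conditions: MeMgBr, LaCl3·2LiCl (30 mol %), THF, −30 °C; aq. NH4Cl
Reagents that add atoms: methylmagnesium bromide, C[Mg]Br
Why: Grignard 1,2-addition should occur on the convex face of the rigid bridged tricycle, anti to the axial C5–C1 bond and the oxasilinane ring, which places the methyl group trans and the hydroxyl cis to that bond.

**Step 8**
Reactants: 16
Product: 17 6-methyl-10-{3-[(4-methoxyphenyl)methoxy]propyl}spiro[4.5]dec-1-ene-6,9-diol (6-OH, 9-OH, C10 chain and C5–C1 bond all cis on the cyclohexane)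
Conditions: Bu4NF (3 equiv), THF, 0 → 40 °C
Reagents that add atoms: none
Why: Fluoride should open the Si–O bond and then cleave the vinyl–silicon bond by protodesilylation through a pentacoordinate silicate assisted by the neighbouring tertiary alkoxide, removing the tether without moving the alkene.

**Step 9**
Reactants: 17
Product: 18 6-hydroxy-6-methyl-10-{3-[(4-methoxyphenyl)methoxy]propyl}spiro[4.5]dec-1-en-9-one
Conditions: Dess–Martin periodinane, CH2Cl2, rt
Reagents that add atoms: none
Why: Dess–Martin oxidation of the only secondary alcohol under near-neutral conditions should spare the tertiary alcohol and the α-stereocentre at C10.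

**Step 10**
Reactants: 18
Product: 20 3-methyl-4,5-dihydroisoxazole cis-fused to C1–C2 of 18 (ring O on C1, C=N carbon on C2, both on the cyclopentane face of C6), via chloromagnesium alkoxide 19 (not isolated)
Conditions: i-PrMgCl (1.0 equiv), CH2Cl2, −78 °C; then CH3C(Cl)=NOH, Et3N (slow addition), −78 → 0 °C
Reagents that add atoms: N-hydroxyacetimidoyl chloride, CC(Cl)=NO
Why: In this magnesium alkoxide-directed 1,3-dipolar cycloaddition of acetonitrile oxide, coordination of the dipole oxygen to the magnesium of the tertiary alkoxide should deliver it to the nearer alkene carbon C1 on the alkoxide face, and the cis ring fusion sets C2 at once.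

**Step 11**
Reactants: 20
Product: 21 9-hydroxy-9-(prop-1-en-2-yl) derivative of 20 (tertiary allylic alcohol, propenyl trans to the C10 chain)
Conditions: CH2=C(CH3)MgBr (3 equiv), LaCl3·2LiCl (30 mol %), THF, −30 → 0 °C
Reagents that add atoms: isopropenylmagnesium bromide, CC(=C)[Mg]Br
Why: Lanthanum-promoted Grignard 1,2-addition to the C9 ketone with enolisation suppressed; the isoxazoline masks the future methyl ketone and the new carbinol stereocentre is removed in step 15.

**Step 12**
Reactants: 21
Product: 22 2-acetyl-6-methyl-10-{3-[(4-methoxyphenyl)methoxy]propyl}-9-(prop-1-en-2-yl)spiro[4.5]decane-1,6,9-triol (1-OH and 2-acetyl cis, both on the face of C6)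
Conditions: Mo(CO)6, MeCN/H2O, 80 °C
Reagents that add atoms: water, O
Why: Reductive N–O cleavage of the isoxazoline and hydrolysis of the β-hydroxy imine should unveil the cis-β-hydroxy methyl ketone without touching the alkene or the benzyl ether.

**Step 13**
Reactants: 22
Product: 23 1,6-O-(di-tert-butylsilanediyl) derivative of 22
Conditions: t-Bu2Si(OTf)2, 2,6-lutidine, CH2Cl2, 0 °C
Reagents that add atoms: di-tert-butylsilyl bis(trifluoromethanesulfonate), CC(C)(C)[Si](OS(=O)(=O)C(F)(F)F)(OS(=O)(=O)C(F)(F)F)C(C)(C)C
Why: Silylene formation across the syn-1,3-diol (C1–OH, C6–OH) protects the aldol hydroxyl against retro-aldol and elimination and prevents hemiketal formation with the acetyl group, while the hindered isolated C9 hydroxyl stays free.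

**Step 14**
Reactants: 23
Product: 25 terminal enol trifluoromethanesulfonate of the acetyl group of 23 (a 1-substituted vinyl triflate at C2), via dipotassium enolate 24 (not isolated)
Conditions: KN(SiMe3)2 (2.2 equiv), THF, −78 °C; then PhNTf2 (1.1 equiv), −78 → −20 °C
Reagents that add atoms: N-phenylbis(trifluoromethanesulfonimide), O=S(=O)(N(c1ccccc1)S(=O)(=O)C(F)(F)F)C(F)(F)F
Why: Kinetic deprotonation of the methyl group of the methyl ketone and O-sulfonylation of the enolate give the terminal enol triflate, the tertiary alkoxide being too hindered to be sulfonylated.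

**Step 15**
Reactants: 25
Product: 26 (Z)-enal: the 9-hydroxy-9-propenyl unit of 25 transposed to a 9-ylidenepropanal, CHO cis to C10
Conditions: C5H5NH[CrO3Cl] (pyridinium chlorochromate), 4 Å MS, CH2Cl2, rt
Reagents that add atoms: pyridinium chlorochromate, [O-][Cr](=O)(=O)Cl.c1cc[nH+]cc1
Why: Babler–Dauben oxidative transposition ([3,3] shift of the chromate ester of the tertiary allylic alcohol, then oxidation) gives the tetrasubstituted enal, and the (Z)-isomer, with the smaller formyl group next to the substituted ring carbon C10, is expected as the more stable one.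

**Step 16**
Reactants: 26
Product: 27 primary alcohol from 26 (4-methoxybenzyl group removed)
Conditions: DDQ, CH2Cl2/pH 7 buffer, 0 °C
Reagents that add atoms: none
Why: Oxidative cleavage of the 4-methoxybenzyl ether is done before any electron-rich polyene is present.

**Step 17**
Reactants: 27
Product: 28 (2Z)-2-{1,6-dihydroxy-10-(3-hydroxypropyl)-6-methyl-2-[1-(trifluoromethanesulfonyloxy)ethenyl]spiro[4.5]decan-9-ylidene}propanal
Conditions: HF·pyridine, pyridine, THF, 0 °C → rt
Reagents that add atoms: none
Why: Fluoride-mediated cleavage of the silylene should free the 1,3-diol while the enal and the vinyl triflate are stable.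

**Step 18**
Reactants: 29 prop-2-yn-1-ol; 30 5-bromo-2-methylpent-2-ene
Product: 33 (Z)-3-iodo-2-(4-methylpent-3-en-1-yl)prop-2-en-1-ol, via Grignard reagent 31 (not isolated), via alkenylmagnesium alkoxide 32 (not isolated)
Conditions: Mg, THF (30 → 31, 2.5 equiv); 29, CuI (10 mol %), THF, −10 °C → rt; then I2, −40 → 0 °C
Reagents that add atoms: iodine, II
Why: Copper-catalysed anti-carbomagnesiation of the propargylic alkoxide puts the alkyl group on the carbinol-bearing alkyne carbon and magnesium cis to the CH2O group in a chelate, and iodinolysis with retention gives the (Z)-iodide.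

**Step 19**
Reactants: 33; 34 (E)-1,2-bis(tributylstannyl)ethene
Product: 35 (2Z,4E)-2-(4-methylpent-3-en-1-yl)-5-(tributylstannyl)penta-2,4-dien-1-ol
Conditions: 34 (3 equiv), Pd2(dba)3 (2.5 mol %), AsPh3, DMF, rt
Reagents that add atoms: none
Why: Stille mono-coupling of the alkenyl iodide with the bis-stannane (in excess) proceeds with retention at both alkenes and leaves one stannyl group for the final coupling.

**Step 20**
Reactants: 28; 35
Product: 36 CNP0249558.2, (2Z)-2-{1,6-dihydroxy-10-(3-hydroxypropyl)-6-methyl-2-[(3E,5Z)-6-(hydroxymethyl)-10-methylundeca-1,3,5,9-tetraen-2-yl]spiro[4.5]decan-9-ylidene}propanal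
Conditions: Pd(PPh3)4 (5 mol %), LiCl (3 equiv), THF, 50 °C
Reagents that add atoms: none
Why: Stille coupling of the enol triflate with the dienylstannane, with retention of alkene geometry, closes the cross-conjugated triene under neutral conditions that the free hydroxyls and the enal should tolerate.

**Compound list**

1 | 1,4-dioxaspiro[4.5]dec-6-en-8-one | O=C1C=CC2(CC1)OCCO2 | starting material
2 | 1-[(3-bromopropoxy)methyl]-4-methoxybenzene | COc1ccc(COCCCBr)cc1 | starting material
3 | {3-[(4-methoxyphenyl)methoxy]propyl}magnesium bromide (not isolated) | COc1ccc(COCCC[Mg]Br)cc1 | intermediate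
4 | bromomagnesium C7=C8 enolate of (6S)-6-{3-[(4-methoxyphenyl)methoxy]propyl}-1,4-dioxaspiro[4.5]decan-8-one (not isolated) | Br[Mg]OC1=C[C@H](CCCOCc2ccc(OC)cc2)C2(OCCO2)CC1 | intermediate
5 | (6S,7R)-7-[(dimethylamino)methyl]-6-{3-[(4-methoxyphenyl)methoxy]propyl}-1,4-dioxaspiro[4.5]decan-8-one | O=C1CCC2(OCCO2)[C@@H](CCCOCc3ccc(OC)cc3)[C@@H]1CN(C)C | intermediate
6 | N-methyl ammonium iodide of 5 (not isolated) | O=C1CCC2(OCCO2)[C@@H](CCCOCc3ccc(OC)cc3)[C@@H]1C[N+](C)(C)C.[I-] | intermediate
7 | (6S)-6-{3-[(4-methoxyphenyl)methoxy]propyl}-7-methylidene-1,4-dioxaspiro[4.5]decan-8-one (not isolated) | O=C1CCC2(OCCO2)[C@@H](CCCOCc3ccc(OC)cc3)C1=C | intermediate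
8 | 7-spirocyclopropane of (6S)-6-{3-[(4-methoxyphenyl)methoxy]propyl}-1,4-dioxaspiro[4.5]decan-8-one | O=C1CCC2(OCCO2)[C@@H](CCCOCc3ccc(OC)cc3)C14CC4 | intermediate
9 | (8S)-8-{3-[(4-methoxyphenyl)methoxy]propyl}spiro[2.5]octane-4,7-dione | O=C1CCC(=O)[C@@H](CCCOCc2ccc(OC)cc2)C13CC3 | intermediate
10 | dichlorodimethylsilane | C[Si](C)(Cl)Cl | starting material
11 | ethynylmagnesium bromide | C#C[Mg]Br | starting material
12 | chloro(ethynyl)dimethylsilane | C#C[Si](C)(C)Cl | intermediate
13 | lithium alkoxide of (7R,8S)-7-hydroxy-8-{3-[(4-methoxyphenyl)methoxy]propyl}spiro[2.5]octan-4-one (not isolated) | O=C1CC[C@@H](O[Li])[C@@H](CCCOCc2ccc(OC)cc2)C13CC3 | intermediate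
14 | (7R,8S)-7-{[ethynyl(dimethyl)silyl]oxy}-8-{3-[(4-methoxyphenyl)methoxy]propyl}spiro[2.5]octan-4-one | O=C1CC[C@@H](O[Si](C)(C)C#C)[C@@H](CCCOCc2ccc(OC)cc2)C13CC3 | intermediate
15 | bridged tricyclic siloxane (spiro[4.5]dec-1-en-6-one, C1–SiMe2–O–C9 bridge, C10 side chain cis to C9–O) | C1=C2[Si](C)(C)O[C@@H]3CCC(=O)[C@@]2(CC1)[C@@H]3CCCOCc4ccc(OC)cc4 | intermediate
16 | 6-hydroxy-6-methyl analogue of 15 | C1=C2[Si](C)(C)O[C@@H]3CC[C@](C)(O)[C@@]2(CC1)[C@@H]3CCCOCc4ccc(OC)cc4 | intermediate
17 | 6-methyl-10-{3-[(4-methoxyphenyl)methoxy]propyl}spiro[4.5]dec-1-ene-6,9-diol | C1=C[C@]2(CC1)[C@H](CCCOCc3ccc(OC)cc3)[C@H](O)CC[C@]2(C)O | intermediate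
18 | 6-hydroxy-6-methyl-10-{3-[(4-methoxyphenyl)methoxy]propyl}spiro[4.5]dec-1-en-9-one | C1=C[C@]2(CC1)[C@H](CCCOCc3ccc(OC)cc3)C(=O)CC[C@]2(C)O | intermediate
19 | chloromagnesium 6-alkoxide of 18 (not isolated) | C1=C[C@]2(CC1)[C@H](CCCOCc3ccc(OC)cc3)C(=O)CC[C@]2(C)O[Mg]Cl | intermediate
20 | C1–C2 cis-fused 3-methyl-4,5-dihydroisoxazole of 18 (O on C1) | CC1=NO[C@H]2[C@@H]1CC[C@]23[C@H](CCCOCc4ccc(OC)cc4)C(=O)CC[C@]3(C)O | intermediate
21 | 9-hydroxy-9-(prop-1-en-2-yl) derivative of 20 | CC1=NO[C@H]2[C@@H]1CC[C@]23[C@H](CCCOCc4ccc(OC)cc4)[C@@](O)(C(C)=C)CC[C@]3(C)O | intermediate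
22 | 2-acetyl-6-methyl-10-{3-[(4-methoxyphenyl)methoxy]propyl}-9-(prop-1-en-2-yl)spiro[4.5]decane-1,6,9-triol | CC(=O)[C@H]1CC[C@]2([C@H](CCCOCc3ccc(OC)cc3)[C@@](O)(C(C)=C)CC[C@]2(C)O)[C@H]1O | intermediate
23 | 1,6-O-(di-tert-butylsilanediyl) derivative of 22 | CC(=O)[C@H]1CC[C@@]23[C@H](CCCOCc4ccc(OC)cc4)[C@@](O)(C(C)=C)CC[C@]2(C)O[Si](C(C)(C)C)(C(C)(C)C)O[C@@H]13 | intermediate
24 | dipotassium salt of 23, methyl-side enolate and 9-alkoxide (not isolated) | [K]OC(=C)[C@H]1CC[C@@]23[C@H](CCCOCc4ccc(OC)cc4)[C@@](O[K])(C(C)=C)CC[C@]2(C)O[Si](C(C)(C)C)(C(C)(C)C)O[C@@H]13 | intermediate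
25 | terminal enol triflate of 23 | C=C(OS(=O)(=O)C(F)(F)F)[C@H]1CC[C@@]23[C@H](CCCOCc4ccc(OC)cc4)[C@@](O)(C(C)=C)CC[C@]2(C)O[Si](C(C)(C)C)(C(C)(C)C)O[C@@H]13 | intermediate
26 | (Z)-9-ylidenepropanal from 25 (CHO cis to C10) | C=C(OS(=O)(=O)C(F)(F)F)[C@H]1CC[C@@]23[C@H](CCCOCc4ccc(OC)cc4)/C(=C(/C)C=O)CC[C@]2(C)O[Si](C(C)(C)C)(C(C)(C)C)O[C@@H]13 | intermediate
27 | primary alcohol from 26 | C=C(OS(=O)(=O)C(F)(F)F)[C@H]1CC[C@@]23[C@H](CCCO)/C(=C(/C)C=O)CC[C@]2(C)O[Si](C(C)(C)C)(C(C)(C)C)O[C@@H]13 | intermediate
28 | (2Z)-2-{1,6-dihydroxy-10-(3-hydroxypropyl)-6-methyl-2-[1-(trifluoromethanesulfonyloxy)ethenyl]spiro[4.5]decan-9-ylidene}propanal | C=C(OS(=O)(=O)C(F)(F)F)[C@H]1CC[C@]2([C@H](CCCO)/C(=C(/C)C=O)CC[C@]2(C)O)[C@H]1O | intermediate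
29 | prop-2-yn-1-ol | C#CCO | starting material
30 | 5-bromo-2-methylpent-2-ene | CC(C)=CCCBr | starting material
31 | (4-methylpent-3-en-1-yl)magnesium bromide (not isolated) | CC(C)=CCC[Mg]Br | intermediate
32 | (Z)-alkenylmagnesium alkoxide from anti-carbomagnesiation (not isolated) | Br[Mg]/C=C(\CO[Mg]Br)CCC=C(C)C | intermediate
33 | (Z)-3-iodo-2-(4-methylpent-3-en-1-yl)prop-2-en-1-ol | I/C=C(\CO)CCC=C(C)C | intermediate
34 | (E)-1,2-bis(tributylstannyl)ethene | CCCC[Sn](CCCC)(CCCC)/C=C/[Sn](CCCC)(CCCC)CCCC | starting material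
35 | (2Z,4E)-2-(4-methylpent-3-en-1-yl)-5-(tributylstannyl)penta-2,4-dien-1-ol | CCCC[Sn](CCCC)(CCCC)/C=C/C=C(\CO)CCC=C(C)C | intermediate
36 | CNP0249558.2 | C=C(/C=C/C=C(\CO)CCC=C(C)C)[C@H]1CC[C@]2([C@H](CCCO)/C(=C(/C)C=O)CC[C@]2(C)O)[C@H]1O | target

**Totals and risks**

Total step count: 20. Longest linear sequence: 17 steps (1–3, 5–17, 20).

1. Step 6 (proposed new method). The primary radical may be reduced or abstract hydrogen before it captures the tethered alkyne, and the catalyst may be lost as unreactive trivalent samarium. The fallback uses known chemistry, sets out from the magnesium enolate 4 and returns at 18. Enolate 4 would be trapped with acetaldehyde to give the aldol adduct F1, and dehydration (MsCl, Et3N, then DBU) would give the ethylidene ketone F2. Deconjugative α-alkylation of its extended dienolate (KOt-Bu, THF, 4-bromobut-1-ene) should bring the butenyl arm in anti to the side chain, giving the α-vinyl-α-butenyl ketone F3. Ring-closing metathesis with second-generation Grubbs catalyst closes the spirocyclopentene F4, which has the alkene arm cis to the side chain. Methyl Grignard addition (MeMgBr, LaCl3·2LiCl) gives the carbinol ketal F5, and PPTS in aqueous acetone returns ketone 18.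

2. Step 10. Facial or regiochemical control of the cycloaddition may be poor, and the Grignard base may add to or enolise the ketone. The fallback sets out from 18 and returns at 22. A Schenck ene reaction with singlet oxygen (O2, tetraphenylporphyrin, light, then PPh3) can deliver oxygen only to C1, because the other allylic position is the quaternary spiro carbon; it should give the allylic alcohol F6 with the alkene moved to C2=C3 and the hydroxyl on the face of the tertiary hydroxyl. Silylation with (1-bromovinyl)chlorodimethylsilane gives the silyl ether F7. A 5-exo radical cyclisation (Bu3SnH, AIBN) gives the siloxane F8, which is cis-fused by ring constraint and carries the C2 vinyl carbon. Isopropenylmagnesium bromide with LaCl3·2LiCl gives the carbinol F9, and Tamao–Fleming oxidation (H2O2, KF, KHCO3) converts the silylvinyl group to the methyl ketone and returns 22.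

3. Step 15. Alkene geometry may not be controlled, and C10 may epimerise under the acidic chromium conditions. The fallback sets out from 25 and returns at 26. Rhenium-catalysed reversible 1,3-transposition of the tertiary allylic alcohol (O3ReOSiPh3, Et2O) would give the primary allylic alcohols under equilibrium. The (Z)-allylic alcohol F10 is separated and the (E)-isomer resubmitted to the catalyst. Neutral oxidation of F10 with MnO2 gives 26 without touching the geometry.

**Further compounds**

F1 | step 6 | aldol adduct of enolate 4 with acetaldehyde (mixture at the two new centres) | O=C1CCC2(OCCO2)[C@@H](CCCOCc3ccc(OC)cc3)C1C(C)O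
F2 | step 6 | (6S)-7-ethylidene-6-{3-[(4-methoxyphenyl)methoxy]propyl}-1,4-dioxaspiro[4.5]decan-8-one (E/Z mixture) | O=C1CCC2(OCCO2)[C@@H](CCCOCc3ccc(OC)cc3)C1=CC
F3 | step 6 | 7-(but-3-en-1-yl)-7-ethenyl ketone, ethenyl cis to the side chain | O=C1CCC2(OCCO2)[C@@H](CCCOCc3ccc(OC)cc3)[C@]1(C=C)CCC=C
F4 | step 6 | spirocyclopentene ketone ketal (alkene arm cis to the side chain) | O=C1CCC2(OCCO2)[C@@H](CCCOCc3ccc(OC)cc3)[C@@]14C=CCC4
F5 | step 6 | ethylene ketal of 18 | C1=C[C@]2(CC1)[C@H](CCCOCc3ccc(OC)cc3)C3(OCCO3)CC[C@]2(C)O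
F6 | step 10 | 1,6-dihydroxy-6-methyl-10-{3-[(4-methoxyphenyl)methoxy]propyl}spiro[4.5]dec-2-en-9-one | C1=C[C@H](O)[C@]2(C1)[C@H](CCCOCc3ccc(OC)cc3)C(=O)CC[C@]2(C)O
F7 | step 10 | 1-O-[(1-bromoethenyl)dimethylsilyl] ether of F6 | C1=C[C@H](O[Si](C)(C)C(Br)=C)[C@]2(C1)[C@H](CCCOCc3ccc(OC)cc3)C(=O)CC[C@]2(C)O
F8 | step 10 | cis-fused 1-oxa-2-silacyclopentane (methylidene on the carbon bound to C2) | C=C1[Si](C)(C)O[C@H]2[C@@H]1CC[C@]23[C@H](CCCOCc4ccc(OC)cc4)C(=O)CC[C@]3(C)O
F9 | step 10 | 9-hydroxy-9-(prop-1-en-2-yl) derivative of F8 | C=C1[Si](C)(C)O[C@H]2[C@@H]1CC[C@]23[C@H](CCCOCc4ccc(OC)cc4)[C@@](O)(C(C)=C)CC[C@]3(C)O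
F10 | step 15 | (Z)-primary allylic alcohol corresponding to 26 | C=C(OS(=O)(=O)C(F)(F)F)[C@H]1CC[C@@]23[C@H](CCCOCc4ccc(OC)cc4)/C(=C(/C)CO)CC[C@]2(C)O[Si](C(C)(C)C)(C(C)(C)C)O[C@@H]13
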